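## Retrosynthetic overview

- Halimane numbering is used: ring A = C1–C5 + C10, ring B = C5–C10, side chain C11–C16 on C9. The 14,15-diacetate comes from a 13,14,15-triol, made from the (13E)-allylic alcohol by asymmetric epoxidation and Payne opening; C12–C13 comes from a B-alkyl Suzuki coupling onto a C11 vinyl group.
- The C1=C10 alkene with the 5-H comes from a 1-hydroxy-5(10)-ene by an allylic diazene 1,3-transposition; that alcohol comes from the enone of the cycloadduct.
- Ring B (bonds C7–C8 and C9–C10) comes from a catalyst-controlled Diels–Alder reaction of a ring A vinylcyclohexene (C10=C5–C6=C7, C1 as a temporary silyl ether) with (E)-2-methylbut-2-enal (C8=C9, CHO = C11). Ring A is built first by an enantioselective Robinson annulation that sets quaternary C4.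
- Enabling feature: ring B is a cyclohexane in which C8 and C9 carry cis methyl groups (C17, C20) next to a trigonal C10 (C1=C10). Suprafacial addition of the E-enal sets both centres at once, and the C10 centre it also creates is erased later, so endo/exo and diene-face selectivity do not matter.
- Ring order: ring A (step 2), then ring B (step 6).

Key step: step 6

Assumption: in step 6 the catalyst antipode named is the one the accepted transition-state models indicate; if the induction runs the other way, the mirror-image catalyst is taken and nothing else changes.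

## Route

Step 1
Reactants: 1 methyl 2-methyl-3-oxopentanoate; 2 but-3-en-2-one (methyl vinyl ketone)
Product: 3 methyl (2S)-2-methyl-3-oxo-2-(3-oxobutyl)pentanoate
Conditions: [Pd(BINAP)(H2O)2](OTf)2 (5 mol%, antipode chosen for the 2S adduct), THF, −20 °C
Reagents that add atoms: none
Why: Catalytic enantioselective Michael addition in which the chiral enolate of the β-keto ester on divalent palladium adds to the enone from its open face and so sets the quaternary C4 centre; the labile C2 of racemic 1 is funnelled through this common enolate.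

Step 2
Reactants: 3 methyl (2S)-2-methyl-3-oxo-2-(3-oxobutyl)pentanoate
Product: 5 methyl (1S)-2-ethyl-1-methyl-4-oxocyclohex-2-ene-1-carboxylate, via ketol 4 (not isolated)
Conditions: pyrrolidine (0.3 equiv), AcOH (0.3 equiv), toluene, 80 °C then reflux (Dean–Stark)
Reagents that add atoms: none
Why: Enamine-mediated intramolecular aldol condensation (second half of a Robinson annulation) of the terminal methyl ketone onto the hindered propionyl carbonyl closes ring A, and the quaternary centre cannot epimerize.

Step 3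
Reactants: 5 methyl (1S)-2-ethyl-1-methyl-4-oxocyclohex-2-ene-1-carboxylate
Product: 6 methyl (1S)-2-ethenyl-1-methyl-4-oxocyclohex-2-ene-1-carboxylate
Conditions: chloranil (1.3 equiv), t-BuOH, reflux
Reagents that add atoms: none
Why: Quinone dehydrogenation of an enone at its γ,δ-position (the 4-en-3-one to 4,6-dien-3-one type) by hydride abstraction from C7 of the linear dienol gives the vinyl dienone; the blocked C4 rules out aromatization.

Step 4
Reactants: 6 methyl (1S)-2-ethenyl-1-methyl-4-oxocyclohex-2-ene-1-carboxylate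
Product: 7 methyl (1S,4S)-2-ethenyl-4-hydroxy-1-methylcyclohex-2-ene-1-carboxylate
Conditions: 2-methyl-CBS-oxazaborolidine (20 mol%) of the appropriate hand, catecholborane, toluene, −78 °C
Reagents that add atoms: none
Why: Corey–Bakshi–Shibata 1,2-reduction in which the conjugated side acts as the large group, and the catalyst enantiomer is chosen to give the (S)-carbinol at C1, on the ring face of the C4 methyl group.

Step 5
Reactants: 7 methyl (1S,4S)-2-ethenyl-4-hydroxy-1-methylcyclohex-2-ene-1-carboxylate
Product: 8 methyl (1S,4S)-4-[(tert-butyldimethylsilyl)oxy]-2-ethenyl-1-methylcyclohex-2-ene-1-carboxylate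
Conditions: TBSCl, imidazole, DMF, 23 °C
Reagents that add atoms: tert-butyldimethylsilyl chloride, CC(C)(C)[Si](C)(C)Cl
Why: Standard silylation of a secondary allylic alcohol; it leaves an electron-rich, non-coordinating diene whose silyloxy and C4 methyl groups both sit on one face.

Step 6
Reactants: 8 methyl (1S,4S)-4-[(tert-butyldimethylsilyl)oxy]-2-ethenyl-1-methylcyclohex-2-ene-1-carboxylate; 9 (E)-2-methylbut-2-enal
Product: 10 methyl (1S,4S,8R,9S,10R)-1-[(tert-butyldimethylsilyl)oxy]-11-oxo-12,13,14,15,16-pentanorhalim-5-en-18-oate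
Conditions: cationic oxazaborolidine from (S)-B-(2-methylphenyl)-CBS-oxazaborolidine and Tf2NH (20 mol%), CH2Cl2, −78 to −40 °C
Reagents that add atoms: none
Why: This is a chiral-Lewis-acid-catalyzed, normal-demand Diels–Alder reaction: the boron-bound s-trans enal 9 is attacked first at its β-carbon (C8) by the unhindered vinyl terminus C7, which carries the largest HOMO coefficient of the diene, and the bond from the α-carbon C9 to C10 closes in the same concerted, asynchronous event, so the required regiochemistry is the electronically and sterically preferred one. The closest known reaction type is the cationic-oxazaborolidine-catalyzed cycloaddition of 2-substituted enals with acyclic and semicyclic dienes. Ring B is closed as a six-membered ring by intermolecular [4+2] cycloaddition, suprafacial on both partners. The cis relation of C17 and C20 follows stereospecifically from the E geometry of 9, and the absolute configuration (8R,9S) is set by the catalyst, which shields the Si face at C2 of the enal so that the diene adds to the Re face; the C10 centre results from endo approach to the diene face anti to the silyloxy and C4 methyl groups. The step needs only dienophile-face selectivity, because C10 becomes trigonal in step 9 and both C10 epimers converge there; the silyl ether keeps the diene electron-rich, and ester and silyl ether should be inert to the catalyst at low temperature.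

Step 7
Reactants: 10 methyl (1S,4S,8R,9S,10R)-1-[(tert-butyldimethylsilyl)oxy]-11-oxo-12,13,14,15,16-pentanorhalim-5-en-18-oate
Product: 11 methyl (1S,4S,8R,9S,10S)-1-[(tert-butyldimethylsilyl)oxy]-13,14,15,16-tetranorhalima-5,11-dien-18-oate
Conditions: Ph3PCH3Br, KOtBu, THF, 0 to 23 °C
Reagents that add atoms: methyltriphenylphosphonium bromide, C[P+](c1ccccc1)(c1ccccc1)c1ccccc1.[Br-]
Why: Wittig methylenation of a non-enolizable neopentylic aldehyde gives the C11 vinyl group without risk to the adjacent quaternary centre.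

Step 8
Reactants: 11 methyl (1S,4S,8R,9S,10S)-1-[(tert-butyldimethylsilyl)oxy]-13,14,15,16-tetranorhalima-5,11-dien-18-oate
Product: 12 methyl (1S,4S,8R,9S,10S)-1-hydroxy-13,14,15,16-tetranorhalima-5,11-dien-18-oate
Conditions: Bu4NF, THF, 23 to 45 °C; aqueous work-up
Reagents that add atoms: none
Why: Fluoride-induced cleavage of the silyl ether frees the C1 carbinol, and no other group is fluoride-labile.

Step 9
Reactants: 12 methyl (1S,4S,8R,9S,10S)-1-hydroxy-13,14,15,16-tetranorhalima-5,11-dien-18-oate
Product: 14 methyl (4S,8R,9S)-1-oxo-13,14,15,16-tetranorhalima-5(10),11-dien-18-oate, via β,γ-unsaturated ketone 13 (not isolated)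
Conditions: Dess–Martin periodinane, CH2Cl2, 23 °C; aq. NaHCO3 wash; crude in CH2Cl2, DBU (0.2 equiv), 23 °C
Reagents that add atoms: none
Why: Dess–Martin oxidation followed by base-mediated conjugation through the dienolate moves the alkene into the tetrasubstituted 5(10) position, which removes the C10 stereocentre and makes the cycloadduct epimers converge.

Step 10
Reactants: 14 methyl (4S,8R,9S)-1-oxo-13,14,15,16-tetranorhalima-5(10),11-dien-18-oate
Product: 15 methyl (1S,4S,8R,9S)-1-hydroxy-13,14,15,16-tetranorhalima-5(10),11-dien-18-oate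
Conditions: (R)-2-methyl-CBS-oxazaborolidine (0.5 equiv), catecholborane, toluene, −60 to −40 °C
Reagents that add atoms: none
Why: Corey–Bakshi–Shibata reduction of an α-branched cyclic enone, with the C10 side as the large group, so the (R)-catalyst should give the (1S)-allylic alcohol under reagent control.

Step 11
Reactants: 15 methyl (1S,4S,8R,9S)-1-hydroxy-13,14,15,16-tetranorhalima-5(10),11-dien-18-oate
Product: 18 methyl (4S,5S,8R,9S)-13,14,15,16-tetranorhalima-1(10),11-dien-18-oate, via allylic sulfonylhydrazine 16 (not isolated), via allylic diazene 17 (not isolated)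
Conditions: 2-nitrobenzenesulfonylhydrazide (NBSH), PPh3, DEAD, N-methylmorpholine/THF, −30 °C, then 23 °C
Reagents that add atoms: none
Why: Reductive 1,3-transposition of an allylic alcohol: Mitsunobu displacement inverts C1, loss of sulfinic acid gives the monoalkyl diazene, and its retro-ene loss of N2 delivers hydrogen to C5 on the face of the C1–N bond (cis to the C18 ester) while the alkene moves to C1=C10.

Step 12
Reactants: 19 ethyl 3-oxobutanoate (ethyl acetoacetate)
Product: 20 ethyl (2E)-3-{[(trifluoromethyl)sulfonyl]oxy}but-2-enoate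
Conditions: Tf2O, aq. Me4NOH, hexane, 5 to 23 °C
Reagents that add atoms: trifluoromethanesulfonic anhydride, O=S(=O)(OS(=O)(=O)C(F)(F)F)C(F)(F)F
Why: O-sulfonylation of the non-chelated tetramethylammonium enolate of a β-keto ester should give the enol triflate with the triflate trans to the ester (E).

Step 13
Reactants: 18 methyl (4S,5S,8R,9S)-13,14,15,16-tetranorhalima-1(10),11-dien-18-oate; 20 ethyl (2E)-3-{[(trifluoromethyl)sulfonyl]oxy}but-2-enoate
Product: 22 15-ethyl 18-methyl (4S,5S,8R,9S,13E)-halima-1(10),13-diene-15,18-dioate, via B-alkyl-9-BBN adduct 21 (not isolated)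
Conditions: 9-BBN dimer, THF, 0 to 23 °C; then 20, Pd(dppf)Cl2 (5 mol%), AsPh3, K3PO4 (3 M aq.), DMF, 23 °C
Reagents that add atoms: none
Why: Anti-Markovnikov hydroboration selects the monosubstituted vinyl group over the hindered trisubstituted C1=C10 alkene, and the B-alkyl Suzuki–Miyaura coupling with the enol triflate proceeds with retention of geometry to give the 13E enoate.

Step 14
Reactants: 22 15-ethyl 18-methyl (4S,5S,8R,9S,13E)-halima-1(10),13-diene-15,18-dioate
Product: 23 methyl (4S,5S,8R,9S,13E)-15-hydroxyhalima-1(10),13-dien-18-oate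
Conditions: i-Bu2AlH (2.2 equiv), CH2Cl2, −78 °C; Rochelle salt work-up
Reagents that add atoms: none
Why: Hydride reduction of the unhindered conjugated ester to the allylic alcohol should be much faster at −78 °C than attack on the C18 ester, which sits on a quaternary carbon.

Step 15
Reactants: 23 methyl (4S,5S,8R,9S,13E)-15-hydroxyhalima-1(10),13-dien-18-oate
Product: 24 methyl (4S,5S,8R,9S,13S,14S)-13,14-epoxy-15-hydroxyhalim-1(10)-en-18-oate
Conditions: Ti(OiPr)4 (10 mol%), L-(+)-diethyl tartrate (12 mol%), t-BuOOH, 4 Å MS, CH2Cl2, −20 °C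
Reagents that add atoms: tert-butyl hydroperoxide, CC(C)(C)OO
Why: Sharpless asymmetric epoxidation of an (E)-3-methylalk-2-en-1-ol, which with L-(+)-tartrate gives the (2S,3S)-type epoxy alcohol (here 13S,14S) as for geraniol, and it touches only the allylic alcohol alkene, not C1=C10.

Step 16
Reactants: 24 methyl (4S,5S,8R,9S,13S,14S)-13,14-epoxy-15-hydroxyhalim-1(10)-en-18-oate
Product: 27 (4S,5S,8R,9S,13S,14R)-13,14,15-trihydroxyhalim-1(10)-en-18-oic acid, via 14,15-epoxide 25 (not isolated), via triol methyl ester 26 (not isolated)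
Conditions: KOH (2 M aq., excess), t-BuOH/DMSO, 75 to 95 °C; then 1 M HCl to pH 3
Reagents that add atoms: potassium hydroxide (aqueous), [K+].[OH-]; water, O
Why: Payne rearrangement inverts C14 and hydroxide then opens the terminal epoxide at C15, which gives the anti (13S,14R) triol with C13 untouched, and the same hydroxide saponifies the equatorial C18 methyl ester.

Step 17
Reactants: 27 (4S,5S,8R,9S,13S,14R)-13,14,15-trihydroxyhalim-1(10)-en-18-oic acid
Product: 28 (4S,5S,8R,9S,13S,14R)-14,15-diacetoxy-13-hydroxyhalim-1(10)-en-18-oic acid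
Conditions: Ac2O, pyridine, 23 °C; aq. NaHCO3 work-up, then acidify
Reagents that add atoms: acetic anhydride, CC(=O)OC(C)=O
Why: Acetylation takes the primary and secondary hydroxyl groups while the tertiary C13 hydroxyl is inert without an acyl-transfer catalyst, and any mixed anhydride at C18 is hydrolysed during work-up.

## Compound list

1 | methyl 2-methyl-3-oxopentanoate (racemic) | CCC(=O)C(C)C(=O)OC | starting material
2 | but-3-en-2-one (methyl vinyl ketone) | CC(=O)C=C | starting material
3 | methyl (2S)-2-methyl-3-oxo-2-(3-oxobutyl)pentanoate | CCC(=O)[C@@](C)(C(=O)OC)CCC(C)=O | intermediate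
4 | methyl (1S)-2-ethyl-2-hydroxy-1-methyl-4-oxocyclohexane-1-carboxylate (ketol formed in situ; both carbinol epimers) | O=C1CC(O)(CC)[C@@](C)(C(=O)OC)CC1 | intermediate
5 | methyl (1S)-2-ethyl-1-methyl-4-oxocyclohex-2-ene-1-carboxylate | O=C1C=C(CC)[C@@](C)(C(=O)OC)CC1 | intermediate
6 | methyl (1S)-2-ethenyl-1-methyl-4-oxocyclohex-2-ene-1-carboxylate | O=C1C=C(C=C)[C@@](C)(C(=O)OC)CC1 | intermediate
7 | methyl (1S,4S)-2-ethenyl-4-hydroxy-1-methylcyclohex-2-ene-1-carboxylate | O[C@@H]1C=C(C=C)[C@@](C)(C(=O)OC)CC1 | intermediate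
8 | methyl (1S,4S)-4-[(tert-butyldimethylsilyl)oxy]-2-ethenyl-1-methylcyclohex-2-ene-1-carboxylate | CC(C)(C)[Si](C)(C)O[C@@H]1C=C(C=C)[C@@](C)(C(=O)OC)CC1 | intermediate
9 | (E)-2-methylbut-2-enal (tiglic aldehyde) | C/C=C(\C)C=O | starting material
10 | methyl (1S,4S,8R,9S,10R)-1-[(tert-butyldimethylsilyl)oxy]-11-oxo-12,13,14,15,16-pentanorhalim-5-en-18-oate (expected major cycloadduct) | O=C[C@]1(C)[C@@H]2[C@@H](O[Si](C)(C)C(C)(C)C)CC[C@](C)(C(=O)OC)C2=CC[C@H]1C | intermediate
11 | methyl (1S,4S,8R,9S,10S)-1-[(tert-butyldimethylsilyl)oxy]-13,14,15,16-tetranorhalima-5,11-dien-18-oate | C=C[C@]1(C)[C@@H]2[C@@H](O[Si](C)(C)C(C)(C)C)CC[C@](C)(C(=O)OC)C2=CC[C@H]1C | intermediate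
12 | methyl (1S,4S,8R,9S,10S)-1-hydroxy-13,14,15,16-tetranorhalima-5,11-dien-18-oate | C=C[C@]1(C)[C@@H]2[C@@H](O)CC[C@](C)(C(=O)OC)C2=CC[C@H]1C | intermediate
13 | methyl (4S,8R,9S,10S)-1-oxo-13,14,15,16-tetranorhalima-5,11-dien-18-oate (formed in situ) | C=C[C@]1(C)[C@@H]2C(=O)CC[C@](C)(C(=O)OC)C2=CC[C@H]1C | intermediate
14 | methyl (4S,8R,9S)-1-oxo-13,14,15,16-tetranorhalima-5(10),11-dien-18-oate | C=C[C@]1(C)C2=C(CC[C@H]1C)[C@@](C)(C(=O)OC)CCC2=O | intermediate
15 | methyl (1S,4S,8R,9S)-1-hydroxy-13,14,15,16-tetranorhalima-5(10),11-dien-18-oate | C=C[C@]1(C)C2=C(CC[C@H]1C)[C@@](C)(C(=O)OC)CC[C@@H]2O | intermediate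
16 | methyl (1R,4S,8R,9S)-1-[1-(2-nitrobenzenesulfonyl)hydrazin-1-yl]-13,14,15,16-tetranorhalima-5(10),11-dien-18-oate (formed in situ) | C=C[C@]1(C)C2=C(CC[C@H]1C)[C@@](C)(C(=O)OC)CC[C@H]2N(N)S(=O)(=O)c1ccccc1[N+](=O)[O-] | intermediate
17 | methyl (1R,4S,8R,9S)-1-diazenyl-13,14,15,16-tetranorhalima-5(10),11-dien-18-oate (formed in situ) | C=C[C@]1(C)C2=C(CC[C@H]1C)[C@@](C)(C(=O)OC)CC[C@H]2N=N | intermediate
18 | methyl (4S,5S,8R,9S)-13,14,15,16-tetranorhalima-1(10),11-dien-18-oate | C=C[C@]1(C)C2=CCC[C@](C)(C(=O)OC)[C@H]2CC[C@H]1C | intermediate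
19 | ethyl 3-oxobutanoate (ethyl acetoacetate) | CCOC(=O)CC(C)=O | starting material
20 | ethyl (2E)-3-{[(trifluoromethyl)sulfonyl]oxy}but-2-enoate | CCOC(=O)/C=C(\C)OS(=O)(=O)C(F)(F)F | intermediate
21 | methyl (4S,5S,8R,9S)-12-(9-borabicyclo[3.3.1]nonan-9-yl)-13,14,15,16-tetranorhalim-1(10)-en-18-oate (formed in situ) | C1CCC2CCCC1B2CC[C@]1(C)C2=CCC[C@](C)(C(=O)OC)[C@H]2CC[C@H]1C | intermediate
22 | 15-ethyl 18-methyl (4S,5S,8R,9S,13E)-halima-1(10),13-diene-15,18-dioate | CCOC(=O)/C=C(\C)CC[C@]1(C)C2=CCC[C@](C)(C(=O)OC)[C@H]2CC[C@H]1C | intermediate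
23 | methyl (4S,5S,8R,9S,13E)-15-hydroxyhalima-1(10),13-dien-18-oate | OC/C=C(\C)CC[C@]1(C)C2=CCC[C@](C)(C(=O)OC)[C@H]2CC[C@H]1C | intermediate
24 | methyl (4S,5S,8R,9S,13S,14S)-13,14-epoxy-15-hydroxyhalim-1(10)-en-18-oate | OC[C@@H]1O[C@@]1(C)CC[C@]2(C)C3=CCC[C@](C)(C(=O)OC)[C@H]3CC[C@H]2C | intermediate
25 | methyl (4S,5S,8R,9S,13S,14R)-14,15-epoxy-13-hydroxyhalim-1(10)-en-18-oate (formed in situ) | C1O[C@H]1[C@@](C)(O)CC[C@]2(C)C3=CCC[C@](C)(C(=O)OC)[C@H]3CC[C@H]2C | intermediate
26 | methyl (4S,5S,8R,9S,13S,14R)-13,14,15-trihydroxyhalim-1(10)-en-18-oate (formed in situ) | OC[C@@H](O)[C@@](C)(O)CC[C@]1(C)C2=CCC[C@](C)(C(=O)OC)[C@H]2CC[C@H]1C | intermediate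
27 | (4S,5S,8R,9S,13S,14R)-13,14,15-trihydroxyhalim-1(10)-en-18-oic acid | OC[C@@H](O)[C@@](C)(O)CC[C@]1(C)C2=CCC[C@](C)(C(=O)O)[C@H]2CC[C@H]1C | intermediate
28 | (4S,5S,8R,9S,13S,14R)-14,15-diacetoxy-13-hydroxyhalim-1(10)-en-18-oic acid | CC(=O)OC[C@@H](OC(C)=O)[C@@](C)(O)CC[C@]1(C)C2=CCC[C@](C)(C(=O)O)[C@H]2CC[C@H]1C | target

## Step count and risks

Total step count: 17. Longest linear sequence: 16 steps (steps 1–11 and 13–17; step 12 is a one-step side branch).

Steps most likely to fail:

**Step 6 (key cycloaddition).** The hindered α,β-disubstituted enal may react slowly, the catalyst may discriminate the enal faces poorly in the presence of the chiral diene, or the α-carbon may bond to C7 instead of C10. The fallback sets out from 7 and returns at 14, and ties the dienophile to the C1 oxygen.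
- Acylation of 7 with (E)-2-methylbut-2-enoyl chloride (Et3N, DMAP, CH2Cl2) gives the dienyl tiglate F1.
- Heating (o-dichlorobenzene, BHT, 180 °C, high dilution) or treatment with Et2AlCl brings about an intramolecular Diels–Alder reaction. The three-atom ester tether allows only the C9–C10 and C8–C7 bonds and only the diene face that carries the C1 oxygen, and gives the tricyclic γ-lactone F2 through the exo-carbonyl arrangement.
- If the endo arrangement prevails instead, the C1 epimer of 7 (from the CBS catalyst of the hand opposite to that chosen in step 4) is used.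
- Reduction with i-Bu2AlH at −78 °C gives the lactol F3, and Wittig methylenation of its open hydroxy-aldehyde form gives the C1-hydroxy diene F4, the C10 epimer of 12.
- Dess–Martin oxidation and DBU then converge on 14.

**Step 11 (diazene transposition).** The Mitsunobu displacement at the hindered C1 carbinol may be outrun by elimination or by attack at the distal allyl terminus. The fallback sets out from 14 and returns at 18, and replaces the single inversion by a double inversion on palladium.
- Reduction of 14 with the (S)-2-methyl-CBS-oxazaborolidine and catecholborane gives the epimeric (1R)-allylic alcohol F5.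
- ClCO2Me and pyridine convert it into the allylic methyl carbonate F6.
- Zerovalent palladium (Pd2(dba)3, PPh3, THF) with N-isopropylidene-N′-(2-nitrobenzenesulfonyl)hydrazine substitutes at the less hindered terminus C1 with net retention (Tsuji–Trost reaction) to give the N-allyl sulfonylhydrazone F7.
- Hydrolysis (CF3CH2OH/H2O, AcOH) releases diazene 17, which loses dinitrogen to give 18.

**Step 3 (dehydrogenation).** Hydride abstraction from the primary C7 may be slow, or dehydrogenation may turn to C2–C3 and give the cross-conjugated dienone. The fallback sets out from 5 and returns at 6.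
- Thermodynamic enol silylation (TMSCl, NaI, Et3N, MeCN, 60 °C) gives the linear silyl dienol ether F8.
- Saegusa–Ito oxidation with Pd(OAc)2 (divalent palladium, MeCN, 23 °C) removes a hydrogen from C7 and gives 6.

Further compounds
F1 | step 6 | methyl (1S,4S)-2-ethenyl-1-methyl-4-{[(2E)-2-methylbut-2-enoyl]oxy}cyclohex-2-ene-1-carboxylate | C/C=C(\C)C(=O)O[C@@H]1C=C(C=C)[C@@](C)(C(=O)OC)CC1
F2 | step 6 | tricyclic γ-lactone: 11,1-lactone of the 18-methyl ester of 1-hydroxy-12,13,14,15,16-pentanorhalim-5-ene-11,18-dioic acid, with 10-H on the face opposite to that in 10 | O=C1O[C@H]2CC[C@](C)(C(=O)OC)C3=CC[C@@H](C)[C@@]1(C)[C@@H]23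
F3 | step 6 | lactol of F2 (both anomers) | OC1O[C@H]2CC[C@](C)(C(=O)OC)C3=CC[C@@H](C)[C@@]1(C)[C@@H]23
F4 | step 6 | methyl (1S,4S,8R,9S,10R)-1-hydroxy-13,14,15,16-tetranorhalima-5,11-dien-18-oate | C=C[C@]1(C)[C@H]2[C@@H](O)CC[C@](C)(C(=O)OC)C2=CC[C@H]1C
F5 | step 11 | methyl (1R,4S,8R,9S)-1-hydroxy-13,14,15,16-tetranorhalima-5(10),11-dien-18-oate | C=C[C@]1(C)C2=C(CC[C@H]1C)[C@@](C)(C(=O)OC)CC[C@H]2O
F6 | step 11 | methyl (1R,4S,8R,9S)-1-[(methoxycarbonyl)oxy]-13,14,15,16-tetranorhalima-5(10),11-dien-18-oate | C=C[C@]1(C)C2=C(CC[C@H]1C)[C@@](C)(C(=O)OC)CC[C@H]2OC(=O)OC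
F7 | step 11 | methyl (1R,4S,8R,9S)-1-[1-(2-nitrobenzenesulfonyl)-2-(propan-2-ylidene)hydrazin-1-yl]-13,14,15,16-tetranorhalima-5(10),11-dien-18-oate | C=C[C@]1(C)C2=C(CC[C@H]1C)[C@@](C)(C(=O)OC)CC[C@H]2N(N=C(C)C)S(=O)(=O)c1ccccc1[N+](=O)[O-]
F8 | step 3 | methyl (1S)-2-ethylidene-1-methyl-4-[(trimethylsilyl)oxy]cyclohex-3-ene-1-carboxylate (E/Z mixture) | C[Si](C)(C)OC1=CC(=CC)[C@@](C)(C(=O)OC)CC1
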